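(The numbers of this flask belong to no real substance; the result is computed.)

The question is how much target stands at the end of each flask as the catalyst loading rises.

| setting | autumn | summer | dawn | dusk | midnight |
|---|---|---|---|---|---|
| starting material | 1.1 M (fed, over 5.0 h) | 1.1 M (fed, over 5.0 h) | 1.1 M (fed, over 5.0 h) | 1.1 M (fed, over 5.0 h) | 1.1 M (fed, over 5.0 h) |
| catalyst | 0.60 mM | 1.5 mM | 5.0 mM | 15 mM | 50 mM |
| time | 2.5 d | 2.5 d | 2.5 d | 2.5 d | 2.5 d |

* amount of target at the end, in percent of the starting material charged for autumn, summer, dawn, dusk, midnight, in this order
* how the row runs (rises all the way / falls all the way / rises, then falls / hardly changes / falls, then rises)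

    target + catalyst ⇌ isomer of the product A + catalyst, rate k1*[catalyst]*[target] forward; the back reaction follows from the equilibrium constant (K1 = 4.8, k1 = 0.0017 /M/s)
    isomer of the product A + catalyst ⇌ isomer of the product B + catalyst, rate k2*[catalyst]*[isomer of the product A] forward; the back reaction follows from the equilibrium constant (K2 = 1.4, k2 = 3.8 × 10⁻⁴ /M/s)
    starting material + catalyst ⇌ target + catalyst, rate k3*[starting material]*[catalyst] forward; the back reaction follows from the equilibrium constant (K3 = 2.2, k3 = 0.0015 /M/s)
    target → over-reaction product (k4 = 1.9 × 10⁻⁵ /s)

- "hardly changes" means that all values lie within two and a half points (for a concentration: within two and a half percent of the largest)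
- run time (autumn): 2.5 d

The reagent charged in the smaller amount is the catalyst, and its balance is short. It stands on both sides of each catalysed step, so its concentration stays as charged and each catalysed step is pseudo-first-order, with a constant equal to rate constant times catalyst.

In the autumn flask, starting material therefore opens by feeding target with a supply constant of 0.0778 /d. The feed is shorter than the run, so this reckoning treats the charge as present from the start. The supply slows as starting material falls, by a slowing factor of 1.21 over the autumn run.

Target leaves the autumn flask with a drain constant of 1.77 /d, which counts over-reaction, the forward step to isomer of the product A and the way back to starting material. The drain is faster than the supply, so target follows its falling supply, and this reckoning puts it at 3.79% of the charge at the end of the autumn run. This relay yield, the supply constant over the drain constant less the supply constant, divided by the slowing factor, counts no return of target from isomer of the product A.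

Raising the catalyst lifts the supply constant in proportion, but the slowing factor grows exponentially:

| Flask | Slowing factor | Relay yield |
|---|---|---|
| autumn | 1.21 | 3.79% |
| summer | 1.63 | 6.81% |
| dawn | 5.05 | 6.34% |
| dusk | 129 | 0.541% |
| midnight | 1.09 × 10⁷ | <0.001% |

Read from autumn to midnight, the relay yields commit this reckoning to a row that rises, then falls.

The forecast reads 3.8%, 7.1%, 8.6%, 4.5% and 4%, a row that rises, then falls, on the ground that at low catalyst “its level tracks the catalysed supply from the starting material”; unlike this reckoning, it peaks at dawn and keeps target at midnight.

The simulation gives 3.77%, 6.99%, 8.52%, 4.60% and 4.03%, and the row rises, then falls.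

The relay yield of 3.79% stands beside 3.77% in autumn, and 6.81% stands beside 6.99% in summer. At midnight the relay yield of <0.001% lies far below the 4.03% in the flask. In the autumn flask, part of the reason target stays low is its loss to over-reaction product: with that loss taken away, autumn target stands at 14.7% instead of 3.77%.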